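If each E formed consumes one X, a flask charged with less X than J has a ceiling on E that a faster pace cannot lift. The reckoning therefore takes two rounds: first the pace, then the X which that pace asks for.

| setting | Saturday's | Friday's | Wednesday's | gamma | eta |
|---|---|---|---|---|---|
| J | 0.013 M | 0.018 M | 0.017 M | 0.025 M | 0.017 M |
| X | 0.0187 M | 0.0187 M | 0.010 M | 0.0100 M | 0.0187 M |
| G | 0.14 mM | 0.14 mM | 0.14 mM | 0.14 mM | 0.14 mM |
| temperature | 20 °C | 32 °C | 20 °C | 40 °C | 25 °C |
| remark | run made earlier | run made earlier | run made earlier |  |  |
| time |  |  |  | 12 h | 12 h |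

| run | time / h | E / % | J / % |
|---|---|---|---|
| Saturday's | 0.667 | 3.9 | 94.7 |
| Saturday's | 1.33 | 9.2 | 90.7 |
| Saturday's | 2.50 | 16.3 | 84.5 |
| Saturday's | 4.00 | 26.3 | 73.3 |
| Saturday's | 8.00 | 52.1 | 44.6 |
| Friday's | 0.833 | 21.8 | 79.0 |
| Friday's | 2.00 | 46.8 | 52.8 |
| Friday's | 4.00 | 78.9 | 21.4 |
| Friday's | 6.00 | 94.5 | 6.2 |
| Friday's | 8.00 | 99.0 | 0.2 |
| Wednesday's | 0.667 | 2.7 | 95.3 |
| Wednesday's | 1.33 | 7.6 | 90.9 |
| Wednesday's | 2.50 | 15.3 | 84.1 |
| Wednesday's | 4.00 | 24.3 | 74.9 |
| Wednesday's | 8.00 | 44.4 | 56.2 |

(each reading ± 1 percentage point)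

- the analysis behind the earlier runs scatters by 1 percentage point, standard deviation

* which one finishes higher in amount of E, in percent of the J charged ("neither" within 2 percentage points) (gamma / eta / neither)
* amount of E at the end, in percent of the J charged, gamma
* amount of E at the end, in percent of the J charged, eta

Down each table, E + J stays near 100%, so J appears to go cleanly to E. Saturday's E grows by 0.847 mM h⁻¹ up to its last reading. Wednesday's, with 0.010 M of X against Saturday's 0.0187 M, grows by 0.944 mM h⁻¹, which is not slower. These two runs differ in J as well as in X, so the comparison does not isolate X, but the run with less X did not run slower. One X per E therefore remains an assumption, though Friday's 99.0% of E fits it. Friday's first readings give 4.21 mM h⁻¹, faster than either run at 20 °C.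

First round for gamma, which is hotter than Friday's run: Friday's pace covers its J in 5.94 h, within the 12 h, so the first answer is 100%. Second round: that E asks for 0.025 M of X, more than the 0.0100 M charged. For gamma the ceiling c, X charged over J charged, is 40.0%, and this reckoning ends there.

For eta, c is 110%, above 100%, so the J charge bounds E and the pace matters. Saturday's pace gives 59.8% in 12 h, already above gamma's ceiling, and Friday's pace passes the charge in 4.04 h. Eta, between those temperatures, should therefore finish higher.

The forecast names eta, with 40% (37% to 46%) for gamma and 92% (82% to 99%) for eta, calling the one-to-one use of X “likely but unproven”.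

The simulation gives 40.0% for gamma and 97.1% for eta, so eta finishes higher.

    J + G → D (k = 1.90 L mol⁻¹ s⁻¹, Ea = 48.0 kJ mol⁻¹)
    X + D → L (k = 1.40 L mol⁻¹ s⁻¹, Ea = 54.0 kJ mol⁻¹)
    L → G + E (k = 0.00940 s⁻¹, Ea = 88.0 kJ mol⁻¹)
    X + L ⇌ Q, settled at all times (K = 47.0 L mol⁻¹, ΔH = −79.0 kJ mol⁻¹)
    (constants at 25 °C)

Gamma stops at its ceiling 40.0% because X, the limiting reagent, is consumed: the same run without that wearing away of X gives 100% instead of 40.0%. At 6.00 h gamma already holds 40.0% of E, 0% of X and 59.4% of J, and a reading ten times later changes nothing.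

The neighbour with 0.0063 M of J has c = 159%, so the ceiling is the J charge, with 37.0% of the X to spare. The simulation gives 100% of E and 37% of X left.

Readings and results were generated by integration on assumed constants, noise included.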